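## The problem

Larreantin is a 2-methoxy-1,4-naphthoquinone (ring A: C1(=O), C2(OMe), C3–H, C4(=O), C4a, C8a) fused to a benzenoid ring B that is substituted on every carbon except C5. Ring B carries a 4-hydroxy-3-methoxybenzyl group on C6, a methyl group on C7 and a 4-hydroxy-3-methoxyphenyl group on C8. The difficulty is regiochemical: three different carbon substituents must sit in a fixed order on contiguous carbons of ring B, and the methoxy group of ring A must end up on C2, next to the carbonyl that lies peri to the C8 aryl group. There is no stereocentre, and the pendant ring at C8 has only hydrogen in its ortho positions, so nothing stereochemical has to be set. The sensitive groups are the methoxyquinone (a vinylogous ester open to bases, nucleophiles and reductants), the two guaiacol hydroxyls (which do not survive quinone-forming oxidants) and the doubly benzylic C6 methylene. The quinone must therefore appear late from an aromatic ether, and the phenols must stay masked to the end. The feature that allows a short ring B construction is that C8 bears an aryl group and is bonded to C8a, with C7 and C6 next in line and C5 a CH. A but-3-yn-2-one chain on C4a maps onto C5 (CH2), C6 (C=O), C7 and C8 (alkyne); attack of C8a on the aryl-bearing alkyne carbon under an iodonium electrophile closes ring B and leaves iodine on C7 and hydroxyl on C6 as two handles of different reactivity. The trap is that the C2 oxygen is para to C4a, the carbon that carries the chain. A para-alkoxy group diverts this type of closure to ipso attack at C4a and, after loss of its alkyl group, to a spiro[4.5]trienone, so C2 must not be an ether while ring B is closed.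

## Retrosynthesis

**Phenols and quinone.** Larreantin 21 is traced to its O,O-dibenzyl ether 19 (two O–CH2Ph bonds) and 19 to the 1,2,4-trimethoxynaphthalene 18 (the two C=O groups back to C1–OMe and C4–OMe). Only heteroatom bonds are touched, so the full carbon skeleton is already present in 18. Benzyl is chosen because it survives organolithium, iodonium, triflation, organozinc and alkoxide conditions and is removed without base. The forward steps must oxidise the most electron-rich arene selectively, then cleave the benzyl ethers in the presence of a reducible quinone.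

**C2–OMe.** In 18 the C2–O bond is cut back to the C2–Cl bond of 17. This cut is what the ring closure demands: with chlorine para to C4a the closure has no reason to turn to the ipso carbon, and the chlorine is inert to the palladium–phosphine catalysts of the two C–C couplings. An O-sulfonyl group would serve the same purpose but would cost a phenol synthesis and a deprotection, whereas chlorine is installed in one step. The forward reaction is a palladium-catalysed C–O coupling with methanol on an electron-rich aryl chloride.

**C6–CH2.** Cutting the C6–CH2Ar bond of 17 gives the aryl triflate 13 and the benzylic chloride 15, used as its zinc reagent 16. This is preferred over a Friedel–Crafts benzylation, which could not be directed to C6. It removes one of the two guaiacyl units and leaves a naphthalene with a single remaining handle. The forward reaction must couple at C6–OTf and leave C2–Cl alone.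

**C7–CH3 and C6–OTf.** Triflate 13 comes from the iodo triflate 12 (C7–CH3 bond) and 12 from the iodonaphthol 11 (O–S bond). The order I before OTf is the natural order of oxidative addition, so no protecting-group change is needed between the two couplings. The forward methylation must discriminate C–I from C–OTf and C–Cl at a hindered position.

**C8–C8a (key).** Cutting C8–C8a in 11, with the iodine removed from C7 and C6–OH returned to a ketone, gives the ynone 9. This single cut removes ring B and reduces the problem to a benzyl alkynyl ketone with two arenes. Against cycloaddition approaches to ring B it has the advantage that the position of every substituent follows from connectivity. The forward reaction requires attack at C8a and not at C4a, and at the aryl-bearing alkyne carbon and not the carbonyl-bearing one.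

**Ynone.** The C(=O)–C(sp) bond of 9 is cut to the N-methoxy-N-methylamide 4 and the terminal alkyne 6, used as its lithium acetylide 7. Amide 4 comes from the chloro acid 2, and 2 from commercial (2,5-dimethoxyphenyl)acetic acid 1 by ring chlorination. Alkyne 6 comes from O-benzylvanillin 5 by one-carbon homologation, and chloride 15 from the benzylic alcohol 14. All three starting materials are catalogue chemicals.

## Roads not taken

**Alternative 1:** Dehydrogenative styrene–yne Diels–Alder reaction. The cut is through C6–C7 and C8–C8a. Forward, the propargyl cinnamate A1 is heated in an oxidising high-boiling solvent; the styrene unit serves as diene and the aryl alkyne as dienophile, giving the arylnaphthalene lactone A2 with loss of H2.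
- Merits: two ring bonds and the lactone form in one step from two simple halves. Because the reaction is pericyclic, ring A can carry all three methoxy groups from the start, with no ipso problem and no late methoxylation. In this respect it is better than the chosen plan, which needs two extra steps for the C2 oxygen.
- Weak points: A2 has the wrong oxidation states on both ring B substituents. The lactone carbonyl on C6 must take up exactly one aryl nucleophile and be deoxygenated to CH2Ar, and the C7–CH2O arm must be reduced to CH3. The cycloaddition also needs high temperature and can stop partly at the dihydronaphthalene.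
- Comparison: the chosen plan delivers C6 and C7 from the key step as C–OTf and C–I, the oxidation states that cross-couplings use directly.

**Alternative 2:** Biomimetic Diels–Alder reaction of a lignan-type diene with a bromomethoxyquinone. The cut is through C8–C8a and C4a–C5. Forward, the (E)-diene A3 adds to the brominated double bond of 2-bromo-6-methoxy-1,4-benzoquinone A4; loss of HBr gives the 5,8-dihydronaphthoquinone A5, which only needs aromatisation and desilylation.
- Merits: this is probably the shortest road. The methoxyquinone is intact from the start and aromatisation is nearly spontaneous. In step count and convergence it is better than the chosen plan.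
- Weak points: A3 is a crowded, electron-rich 1-aryl-2,3-disubstituted diene that needs its own geometry-controlled synthesis and is prone to acid-induced isomerisation and polymerisation. The position of the methoxy group relative to the C8 aryl group rests on the orienting effect of bromine on a diene whose two termini differ only moderately. A wrong regioisomer would be a 3-methoxy isomer that is hard to separate and hard to tell apart.
- Comparison: the chosen plan fixes this relationship through bonds that exist before the ring is closed, and uses only standard C–C bond formations, at the price of more steps.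

**Alternative 3:** Carbonylative acylpalladation closing the quinone ring. The cut is through C4a–C4 and C4–C3. Forward, the aryl iodide A6 undergoes oxidative addition, CO insertion, 6-endo acylpalladation of the methoxy enone terminus and β-hydride elimination to give A7, which is the same compound as 19 of the chosen route.
- Merits: the quinone is formed without an oxidant and the C2 methoxy group is present from the start, so both the tetravalent-cerium oxidation and the late methoxylation are avoided.
- Weak points: the key step does nothing for the real difficulty, the pentasubstituted ring B. A6 would have to be made by a benzannulation as demanding as the chosen one. The 6-endo acylpalladation of an α-alkoxy enone competes with 5-exo closure and with direct Heck cyclisation before CO uptake, and has little support on this substrate type.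
- Comparison: the chosen plan spends its key step on ring B, where the complexity lies, and forms ring A's quinone by a routine oxidation.

Key step: step 5

Remark on names: all naphthalene intermediates carry the locants of the target (C1 and C4 the quinone carbons, C2 the methoxy-bearing carbon, C8 the aryl-bearing carbon) and not lowest locants.
Remark on stereochemistry: the target has no stereocentre and the C8–aryl axis is taken as freely rotating.

## Route

Step 1
Reactants: 1 (2,5-dimethoxyphenyl)acetic acid
Product: 2 (4-chloro-2,5-dimethoxyphenyl)acetic acid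
Conditions: SO2Cl2 (1.05 equiv), AcOH, 20 °C
Reagents that add atoms: sulfuryl chloride, O=S(=O)(Cl)Cl
Why: Electrophilic aromatic chlorination; of the three free positions, each ortho to one methoxy group, the one para to the CH2CO2H group is the least hindered and is the usual site of halogenation in 2,5-dimethoxyphenylalkyl compounds. One equivalent of reagent limits dichlorination.

Step 2
Reactants: 2 (4-chloro-2,5-dimethoxyphenyl)acetic acid
Product: 4 2-(4-chloro-2,5-dimethoxyphenyl)-N-methoxy-N-methylacetamide, via acyl imidazolide 3 (not isolated)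
Conditions: 1,1'-carbonyldiimidazole (1.1 equiv), CH2Cl2, 20 °C; then MeNH(OMe)·HCl (1.2 equiv), 20 °C
Reagents that add atoms: N,O-dimethylhydroxylamine hydrochloride, CNOC.Cl
Why: Amide formation through the acyl imidazolide; no acid chloride is involved, so ketene formation from the arylacetic acid is avoided.

Step 3
Reactants: 5 4-(benzyloxy)-3-methoxybenzaldehyde
Product: 6 1-(benzyloxy)-4-ethynyl-2-methoxybenzene
Conditions: dimethyl (1-diazo-2-oxopropyl)phosphonate (1.3 equiv), K2CO3 (2 equiv), MeOH/THF, 20 °C
Reagents that add atoms: dimethyl (1-diazo-2-oxopropyl)phosphonate, COP(=O)(OC)C(=[N+]=[N-])C(C)=O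
Why: Ohira–Bestmann (Seyferth–Gilbert) homologation: methanolysis of the reagent gives the diazomethylphosphonate anion, which olefinates the non-enolisable aldehyde; loss of N2 and a 1,2-shift in the alkylidene carbene give the terminal alkyne.

Step 4
Reactants: 6 1-(benzyloxy)-4-ethynyl-2-methoxybenzene; 4 2-(4-chloro-2,5-dimethoxyphenyl)-N-methoxy-N-methylacetamide
Product: 9 4-[4-(benzyloxy)-3-methoxyphenyl]-1-(4-chloro-2,5-dimethoxyphenyl)but-3-yn-2-one, via lithium acetylide 7 (not isolated), via lithium hemiaminal alkoxide 8 (not isolated)
Conditions: 6 (1.3 equiv), n-BuLi (1.25 equiv), THF, −78 °C; then 4, −78 to 0 °C; aq. NH4Cl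
Reagents that add atoms: none
Why: Weinreb ketone synthesis: the acetylide adds to the N-methoxy-N-methylamide and the chelated adduct 8 persists until the quench, so no second addition occurs. The acetylide is a weak base and should add at −78 °C faster than it removes the benzylic α-proton.

Step 5
Reactants: 9 4-[4-(benzyloxy)-3-methoxyphenyl]-1-(4-chloro-2,5-dimethoxyphenyl)but-3-yn-2-one
Product: 11 8-[4-(benzyloxy)-3-methoxyphenyl]-2-chloro-7-iodo-1,4-dimethoxynaphthalen-6-ol, via 5H-naphthalen-6-one tautomer 10 (not isolated)
Conditions: ICl (1.05 equiv), CH2Cl2, −78 °C; aq. Na2S2O3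
Reagents that add atoms: iodine monochloride, ClI
Why: ICl delivers I+ to the alkyne carbon next to the carbonyl (C7), so the vinyl cation character develops on C8, where the para-benzyloxyphenyl group stabilises it; the free ortho carbon of ring A (C8a, ortho to the C1 methoxy group) attacks C8 in a 6-endo-dig Friedel–Crafts closure of ring B, and proton loss gives ketone 10, which tautomerises to naphthol 11. The closest known reaction type is the electrophilic iodocyclisation of 1-aryl-3-alkyn-2-ones to 3-iodo-2-naphthols with ICl or I2. The 5-exo mode would place the cation next to the carbonyl and is not expected. The second ortho carbon of ring A is blocked by the C4 methoxy group, so only C8a and the tether carbon C4a can compete. The selectivity needed is C8a over C4a: an alkoxy group on C2 (para to C4a) would direct the closure to C4a and, through loss of its alkyl group, to a spiro[4.5]trienone, so C2 carries chlorine, which gives C4a neither lone-pair assistance nor an exit. An arenium ion formed at C4a could only revert or shift the alkenyl carbon to C8a, which leads to the same naphthol. No stereocentre is formed. A single equivalent of ICl at −78 °C is used so that neither C3 of ring A nor C5 of the product naphthol is iodinated.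

Step 6
Reactants: 11 8-[4-(benzyloxy)-3-methoxyphenyl]-2-chloro-7-iodo-1,4-dimethoxynaphthalen-6-ol
Product: 12 8-[4-(benzyloxy)-3-methoxyphenyl]-2-chloro-7-iodo-1,4-dimethoxynaphthalen-6-yl trifluoromethanesulfonate
Conditions: Tf2O (1.2 equiv), pyridine, CH2Cl2, 0 °C
Reagents that add atoms: trifluoromethanesulfonic anhydride, FC(F)(F)S(=O)(=O)OS(=O)(=O)C(F)(F)F
Why: O-sulfonylation of the naphthol; the C6 oxygen becomes a cross-coupling leaving group less reactive than the C7 iodide, so the two handles can be used in sequence.

Step 7
Reactants: 12 8-[4-(benzyloxy)-3-methoxyphenyl]-2-chloro-7-iodo-1,4-dimethoxynaphthalen-6-yl trifluoromethanesulfonate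
Product: 13 8-[4-(benzyloxy)-3-methoxyphenyl]-2-chloro-1,4-dimethoxy-7-methylnaphthalen-6-yl trifluoromethanesulfonate
Conditions: MeZnCl (2.0 equiv), Pd(PPh3)4 (5 mol %), THF, 50 °C
Reagents that add atoms: methylzinc chloride, C[Zn]Cl
Why: Negishi coupling: zerovalent palladium with PPh3 inserts into the C7–I bond far faster than into C6–OTf or C2–Cl, and the ortho triflate accelerates this insertion. The small methylzinc reagent transmetalates at the hindered C7 position without attacking the sulfonate.

Step 8
Reactants: 14 [4-(benzyloxy)-3-methoxyphenyl]methanol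
Product: 15 1-(benzyloxy)-4-(chloromethyl)-2-methoxybenzene
Conditions: SOCl2 (1.2 equiv), CH2Cl2, 0 °C; used crude
Reagents that add atoms: thionyl chloride, ClS(Cl)=O
Why: Chlorodehydration through the chlorosulfite; the electron-rich benzylic position ionises easily, so the reaction is fast at 0 °C. The chloride is used without chromatography because it is prone to solvolysis.

Step 9
Reactants: 15 1-(benzyloxy)-4-(chloromethyl)-2-methoxybenzene; 13 8-[4-(benzyloxy)-3-methoxyphenyl]-2-chloro-1,4-dimethoxy-7-methylnaphthalen-6-yl trifluoromethanesulfonate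
Product: 17 6-[4-(benzyloxy)-3-methoxybenzyl]-8-[4-(benzyloxy)-3-methoxyphenyl]-2-chloro-1,4-dimethoxy-7-methylnaphthalene, via benzylzinc chloride 16 (not isolated)
Conditions: 15 (2 equiv), Zn dust, LiCl, THF, 25 °C; then 13, PdCl2(dppf) (5 mol %), THF, 60 °C
Reagents that add atoms: none
Why: LiCl-mediated insertion of zinc into the benzylic chloride gives 16, which has no β-hydrogen and couples with the aryl triflate in a Negishi reaction. With the bidentate dppf ligand the palladium catalyst does not insert into the electron-rich C2–Cl bond.

Step 10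
Reactants: 17 6-[4-(benzyloxy)-3-methoxybenzyl]-8-[4-(benzyloxy)-3-methoxyphenyl]-2-chloro-1,4-dimethoxy-7-methylnaphthalene
Product: 18 6-[4-(benzyloxy)-3-methoxybenzyl]-8-[4-(benzyloxy)-3-methoxyphenyl]-1,2,4-trimethoxy-7-methylnaphthalene
Conditions: MeOH (5 equiv), Pd2(dba)3 (2 mol %), tBuBrettPhos (5 mol %), NaOt-Bu (1.5 equiv), 1,4-dioxane, 60 °C
Reagents that add atoms: methanol, CO
Why: Palladium-catalysed C–O cross-coupling of an aryl chloride with methanol (Buchwald–Hartwig-type etherification); the bulky di-tert-butylbiarylphosphine speeds C–O reductive elimination so that it outruns β-hydride elimination from the palladium methoxide. Benzyl ethers and the diarylmethane are inert to NaOt-Bu.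

Step 11
Reactants: 18 6-[4-(benzyloxy)-3-methoxybenzyl]-8-[4-(benzyloxy)-3-methoxyphenyl]-1,2,4-trimethoxy-7-methylnaphthalene
Product: 19 6-[4-(benzyloxy)-3-methoxybenzyl]-8-[4-(benzyloxy)-3-methoxyphenyl]-2-methoxy-7-methylnaphthalene-1,4-dione (O,O-dibenzyl larreantin)
Conditions: (NH4)2Ce(NO3)6 (2.5 equiv), MeCN/H2O, 0 °C
Reagents that add atoms: water, O
Why: Oxidative demethylation: the trimethoxynaphthalene has by far the lowest oxidation potential in the molecule; its radical cation takes up water at C1 and C4 and loses two molecules of methanol, giving the para-quinone with the C2 methoxy group retained. The benzyloxy-methoxy-substituted rings and the C6 methylene are oxidised much more slowly at 0 °C.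

Step 12
Reactants: 19 6-[4-(benzyloxy)-3-methoxybenzyl]-8-[4-(benzyloxy)-3-methoxyphenyl]-2-methoxy-7-methylnaphthalene-1,4-dione
Product: 21 larreantin [6-(4-hydroxy-3-methoxybenzyl)-8-(4-hydroxy-3-methoxyphenyl)-2-methoxy-7-methylnaphthalene-1,4-dione], via hydroquinone 20 (not isolated)
Conditions: H2 (1 atm), 10% Pd/C, EtOAc, 20 °C; then air, 20 °C
Reagents that add atoms: none
Why: Hydrogenolysis of the two benzyl aryl ethers; the quinone is reduced reversibly to hydroquinone 20 under hydrogen and is restored by air on work-up. Neither the diarylmethane nor the biaryl bond is cleaved under these conditions.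

## Compound list

1 | (2,5-dimethoxyphenyl)acetic acid | COc1ccc(OC)c(CC(O)=O)c1 | starting material
2 | (4-chloro-2,5-dimethoxyphenyl)acetic acid | COc1cc(Cl)c(OC)cc1CC(O)=O | intermediate
3 | 2-(4-chloro-2,5-dimethoxyphenyl)-1-(imidazol-1-yl)ethanone (acyl imidazolide) | COc1cc(Cl)c(OC)cc1CC(=O)n1ccnc1 | intermediate
4 | 2-(4-chloro-2,5-dimethoxyphenyl)-N-methoxy-N-methylacetamide | COc1cc(Cl)c(OC)cc1CC(=O)N(C)OC | intermediate
5 | 4-(benzyloxy)-3-methoxybenzaldehyde | COc1cc(C=O)ccc1OCc1ccccc1 | starting material
6 | 1-(benzyloxy)-4-ethynyl-2-methoxybenzene | COc1cc(C#C)ccc1OCc1ccccc1 | intermediate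
7 | lithium [4-(benzyloxy)-3-methoxyphenyl]acetylide | COc1cc(C#C[Li])ccc1OCc1ccccc1 | intermediate
8 | lithium alkoxide of the N-methoxy-N-methyl hemiaminal formed from 7 and 4 | COc1cc(Cl)c(OC)cc1CC(O[Li])(C#Cc1ccc(OCc2ccccc2)c(OC)c1)N(C)OC | intermediate
9 | 4-[4-(benzyloxy)-3-methoxyphenyl]-1-(4-chloro-2,5-dimethoxyphenyl)but-3-yn-2-one | COc1cc(Cl)c(OC)cc1CC(=O)C#Cc1ccc(OCc2ccccc2)c(OC)c1 | intermediate
10 | 8-[4-(benzyloxy)-3-methoxyphenyl]-2-chloro-7-iodo-1,4-dimethoxy-5H-naphthalen-6-one | COc1c(Cl)cc(OC)c2CC(=O)C(I)=C(c3ccc(OCc4ccccc4)c(OC)c3)c12 | intermediate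
11 | 8-[4-(benzyloxy)-3-methoxyphenyl]-2-chloro-7-iodo-1,4-dimethoxynaphthalen-6-ol | COc1c(Cl)cc(OC)c2cc(O)c(I)c(-c3ccc(OCc4ccccc4)c(OC)c3)c12 | intermediate
12 | 8-[4-(benzyloxy)-3-methoxyphenyl]-2-chloro-7-iodo-1,4-dimethoxynaphthalen-6-yl trifluoromethanesulfonate | COc1c(Cl)cc(OC)c2cc(OS(=O)(=O)C(F)(F)F)c(I)c(-c3ccc(OCc4ccccc4)c(OC)c3)c12 | intermediate
13 | 8-[4-(benzyloxy)-3-methoxyphenyl]-2-chloro-1,4-dimethoxy-7-methylnaphthalen-6-yl trifluoromethanesulfonate | COc1c(Cl)cc(OC)c2cc(OS(=O)(=O)C(F)(F)F)c(C)c(-c3ccc(OCc4ccccc4)c(OC)c3)c12 | intermediate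
14 | [4-(benzyloxy)-3-methoxyphenyl]methanol | COc1cc(CO)ccc1OCc1ccccc1 | starting material
15 | 1-(benzyloxy)-4-(chloromethyl)-2-methoxybenzene | COc1cc(CCl)ccc1OCc1ccccc1 | intermediate
16 | [4-(benzyloxy)-3-methoxybenzyl]zinc chloride | COc1cc(C[Zn]Cl)ccc1OCc1ccccc1 | intermediate
17 | 6-[4-(benzyloxy)-3-methoxybenzyl]-8-[4-(benzyloxy)-3-methoxyphenyl]-2-chloro-1,4-dimethoxy-7-methylnaphthalene | COc1c(Cl)cc(OC)c2cc(Cc3ccc(OCc4ccccc4)c(OC)c3)c(C)c(-c3ccc(OCc4ccccc4)c(OC)c3)c12 | intermediate
18 | 6-[4-(benzyloxy)-3-methoxybenzyl]-8-[4-(benzyloxy)-3-methoxyphenyl]-1,2,4-trimethoxy-7-methylnaphthalene | COc1c(OC)cc(OC)c2cc(Cc3ccc(OCc4ccccc4)c(OC)c3)c(C)c(-c3ccc(OCc4ccccc4)c(OC)c3)c12 | intermediate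
19 | 6-[4-(benzyloxy)-3-methoxybenzyl]-8-[4-(benzyloxy)-3-methoxyphenyl]-2-methoxy-7-methylnaphthalene-1,4-dione (O,O-dibenzyl larreantin) | COC1=CC(=O)c2cc(Cc3ccc(OCc4ccccc4)c(OC)c3)c(C)c(-c3ccc(OCc4ccccc4)c(OC)c3)c2C1=O | intermediate
20 | 6-(4-hydroxy-3-methoxybenzyl)-8-(4-hydroxy-3-methoxyphenyl)-2-methoxy-7-methylnaphthalene-1,4-diol | COc1cc(O)c2cc(Cc3ccc(O)c(OC)c3)c(C)c(-c3ccc(O)c(OC)c3)c2c1O | intermediate
21 | larreantin, 6-(4-hydroxy-3-methoxybenzyl)-8-(4-hydroxy-3-methoxyphenyl)-2-methoxy-7-methylnaphthalene-1,4-dione | COC1=CC(=O)c2cc(Cc3ccc(O)c(OC)c3)c(C)c(-c3ccc(O)c(OC)c3)c2C1=O | target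

## Step count and risks

Total: 12 steps. Longest linear sequence: 10 steps (steps 1, 2, 4, 5, 6, 7, 9, 10, 11, 12).

**Step 5 (key step).** The main risk is partition of the ring closure between C8a and the tether carbon C4a, which keeps an ortho methoxy group (on C4) even though the para position is now chlorine. The second risk is iodination outside the alkyne, at C3 of ring A before closure or at C5 of the product naphthol after it, if the closure is slowed by the electron-withdrawing chlorine.

Fallback: it sets out from amide 4 and forms the same C8–C8a bond with a carbonyl electrophile and the C7 methyl group already in place.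
- Commercial 1-(4-hydroxy-3-methoxyphenyl)propan-1-one is benzylated (BnBr, K2CO3) to 1-[4-(benzyloxy)-3-methoxyphenyl]propan-1-one F1.
- The lithium enolate of F1 (LiN(SiMe3)2, THF, −78 °C) is acylated by 4 in a Claisen-type condensation to give racemic 1-[4-(benzyloxy)-3-methoxyphenyl]-4-(4-chloro-2,5-dimethoxyphenyl)-2-methylbutane-1,3-dione F2.
- Acid-mediated cyclodehydration of F2 (CF3CO2H in CH2Cl2, going to CH3SO3H at 0 °C only if needed, to spare the benzyl ether) is an intramolecular Friedel–Crafts attack of C8a on the aryl ketone. Because carbonyl addition is reversible, it should settle on the six-membered ring and give 8-[4-(benzyloxy)-3-methoxyphenyl]-2-chloro-1,4-dimethoxy-7-methylnaphthalen-6-ol F3.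
- Triflation of F3 (Tf2O, pyridine) returns to the route at 13, so steps 6 and 7 are no longer needed.

**Step 10.** β-Hydride elimination from the palladium methoxide may lead to hydrodechlorination, because C–O reductive elimination is slow for an electron-rich aryl group with an ortho methoxy substituent.

Fallback: from 17, coupling with hydroxide, which has no β-hydrogen (KOH, Pd2(dba)3, tBuXPhos, 1,4-dioxane/H2O, 100 °C), gives 6-[4-(benzyloxy)-3-methoxybenzyl]-8-[4-(benzyloxy)-3-methoxyphenyl]-1,4-dimethoxy-7-methylnaphthalen-2-ol F4. Williamson methylation (MeI, K2CO3, acetone) returns to the route at 18.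

**Step 9.** Wurtz-type homocoupling may occur during zinc insertion into the electron-rich benzylic chloride. Oxidative addition into the electron-rich, ortho-methylated naphthyl triflate may also be slow, so that S–O cleavage back to the naphthol competes.

Fallback: the polarity is reversed. From 13, Miyaura borylation (bis(pinacolato)diboron, PdCl2(dppf), KOAc, 1,4-dioxane, 85 °C) gives 2-{8-[4-(benzyloxy)-3-methoxyphenyl]-2-chloro-1,4-dimethoxy-7-methylnaphthalen-6-yl}-4,4,5,5-tetramethyl-1,3,2-dioxaborolane F5. Suzuki–Miyaura coupling of F5 with benzylic chloride 15 (Pd(PPh3)4, K2CO3, THF/H2O, 70 °C) returns to the route at 17.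

**Step 4.** The acetylide may deprotonate the benzylic α-position of amide 4 instead of adding, and the product ynone may isomerise to the allenyl ketone under base during the quench.

Fallback: from 4, reduction with i-Bu2AlH (THF, −78 °C) gives (4-chloro-2,5-dimethoxyphenyl)acetaldehyde F6. Addition of acetylide 7 to F6 at −78 °C gives racemic 4-[4-(benzyloxy)-3-methoxyphenyl]-1-(4-chloro-2,5-dimethoxyphenyl)but-3-yn-2-ol F7. Oxidation with Dess–Martin periodinane (CH2Cl2, NaHCO3) returns to the route at 9.

**Step 12.** The quinone ring may be over-reduced, or reoxidation may be incomplete, while the benzyl ethers are being cleaved; the hydroquinone may also slow the catalyst.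

Fallback: the benzyl groups are removed before the quinone exists.
- From 18, hydrogenolysis (H2, 10% Pd/C, EtOAc) gives 2-methoxy-4-{[8-(4-hydroxy-3-methoxyphenyl)-1,2,4-trimethoxy-7-methylnaphthalen-6-yl]methyl}phenol F8.
- Acetylation (Ac2O, pyridine) gives the diacetate F9.
- Oxidation with (NH4)2Ce(NO3)6 (MeCN/H2O, 0 °C) gives O,O-diacetyl larreantin F10.
- Acid methanolysis of F10 (HCl, MeOH, 20 °C), under which the methoxyquinone only exchanges with its own solvent, returns to the route at 21.

## Further compounds

F1 | step 5 | 1-[4-(benzyloxy)-3-methoxyphenyl]propan-1-one | CCC(=O)c1ccc(OCc2ccccc2)c(OC)c1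
F2 | step 5 | 1-[4-(benzyloxy)-3-methoxyphenyl]-4-(4-chloro-2,5-dimethoxyphenyl)-2-methylbutane-1,3-dione (racemic) | COc1cc(Cl)c(OC)cc1CC(=O)C(C)C(=O)c1ccc(OCc2ccccc2)c(OC)c1
F3 | step 5 | 8-[4-(benzyloxy)-3-methoxyphenyl]-2-chloro-1,4-dimethoxy-7-methylnaphthalen-6-ol | COc1c(Cl)cc(OC)c2cc(O)c(C)c(-c3ccc(OCc4ccccc4)c(OC)c3)c12
F4 | step 10 | 6-[4-(benzyloxy)-3-methoxybenzyl]-8-[4-(benzyloxy)-3-methoxyphenyl]-1,4-dimethoxy-7-methylnaphthalen-2-ol | COc1c(O)cc(OC)c2cc(Cc3ccc(OCc4ccccc4)c(OC)c3)c(C)c(-c3ccc(OCc4ccccc4)c(OC)c3)c12
F5 | step 9 | 2-{8-[4-(benzyloxy)-3-methoxyphenyl]-2-chloro-1,4-dimethoxy-7-methylnaphthalen-6-yl}-4,4,5,5-tetramethyl-1,3,2-dioxaborolane | COc1c(Cl)cc(OC)c2cc(B3OC(C)(C)C(C)(C)O3)c(C)c(-c3ccc(OCc4ccccc4)c(OC)c3)c12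
F6 | step 4 | (4-chloro-2,5-dimethoxyphenyl)acetaldehyde | COc1cc(Cl)c(OC)cc1CC=O
F7 | step 4 | 4-[4-(benzyloxy)-3-methoxyphenyl]-1-(4-chloro-2,5-dimethoxyphenyl)but-3-yn-2-ol (racemic) | COc1cc(Cl)c(OC)cc1CC(O)C#Cc1ccc(OCc2ccccc2)c(OC)c1
F8 | step 12 | 2-methoxy-4-{[8-(4-hydroxy-3-methoxyphenyl)-1,2,4-trimethoxy-7-methylnaphthalen-6-yl]methyl}phenol | COc1c(OC)cc(OC)c2cc(Cc3ccc(O)c(OC)c3)c(C)c(-c3ccc(O)c(OC)c3)c12
F9 | step 12 | diacetate of F8 (both phenols as acetates) | COc1c(OC)cc(OC)c2cc(Cc3ccc(OC(C)=O)c(OC)c3)c(C)c(-c3ccc(OC(C)=O)c(OC)c3)c12
F10 | step 12 | O,O-diacetyl larreantin | COC1=CC(=O)c2cc(Cc3ccc(OC(C)=O)c(OC)c3)c(C)c(-c3ccc(OC(C)=O)c(OC)c3)c2C1=O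
A1 | alternative 1 | 3-[3-methoxy-4-(methoxymethoxy)phenyl]prop-2-yn-1-yl (E)-3-(2,4,5-trimethoxyphenyl)prop-2-enoate | COCOc1ccc(C#CCOC(=O)/C=C/c2cc(OC)c(OC)cc2OC)cc1OC
A2 | alternative 1 | 8-aryl-1,2,4-trimethoxynaphthalene fused at C6/C7 to a γ-lactone (carbonyl on C6, OCH2 on C7), aryl = 3-methoxy-4-(methoxymethoxy)phenyl | COc1cc(OC)c2cc3C(=O)OCc3c(-c3ccc(OCOC)c(OC)c3)c2c1OC
A3 | alternative 2 | (E)-1-aryl-3-(arylmethyl)-2-methylbuta-1,3-diene, aryl = 4-(tert-butyldimethylsilyloxy)-3-methoxyphenyl | C=C(Cc1ccc(O[Si](C)(C)C(C)(C)C)c(OC)c1)/C(C)=C/c1ccc(O[Si](C)(C)C(C)(C)C)c(OC)c1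
A4 | alternative 2 | 2-bromo-6-methoxy-1,4-benzoquinone | COC1=CC(=O)C=C(Br)C1=O
A5 | alternative 2 | 8-aryl-6-(arylmethyl)-2-methoxy-7-methyl-5,8-dihydronaphthalene-1,4-dione (racemic at C8), aryl = 4-(tert-butyldimethylsilyloxy)-3-methoxyphenyl | COC1=CC(=O)C2=C(C1=O)C(c1ccc(O[Si](C)(C)C(C)(C)C)c(OC)c1)C(C)=C(Cc1ccc(O[Si](C)(C)C(C)(C)C)c(OC)c1)C2
A6 | alternative 3 | 1-{2-[4-(benzyloxy)-3-methoxyphenyl]-4-[4-(benzyloxy)-3-methoxybenzyl]-6-iodo-3-methylphenyl}-2-methoxyprop-2-en-1-one | C=C(OC)C(=O)c1c(I)cc(Cc2ccc(OCc3ccccc3)c(OC)c2)c(C)c1-c1ccc(OCc2ccccc2)c(OC)c1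
A7 | alternative 3 | O,O-dibenzyl larreantin (identical with 19) | COC1=CC(=O)c2cc(Cc3ccc(OCc4ccccc4)c(OC)c3)c(C)c(-c3ccc(OCc4ccccc4)c(OC)c3)c2C1=O
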